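**Retrosynthetic overview**
- Last bond: C10–O (dihydrofuran and 8,9-dione together) by dehydrogenative enol–phenol coupling of a chalcone diosphenol; the chalcone comes from a Claisen–Schmidt condensation one step earlier.
- The gem-dimethylcyclopropane is made by isopropylidene transfer to C6=C7 of a planar cross-conjugated dienone, anti to the angular methyl; this needs C10 to be sp2.
- Key step: intramolecular Diels–Alder of an aryl (E,E)-pentadiene onto C5=C10 of a 3-aryloxy-4-methyl-o-benzoquinone. Ring B and the dihydrofuran close together and C1, C4, C5 are set all-syn. The ether oxygen is the tether here and the furan oxygen at the end: C10–O is released reductively before cyclopropanation and re-formed last.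
- The o-quinone comes from IBX oxidation of a 2-aryloxy-3-methylphenol (SNAr, then Dakin); the diene from a Heck reaction; the aryl core from 2',6'-dihydroxy-4'-methoxyacetophenone.
- Ring order: both benzene rings are bought (one becomes ring A by dearomatisation) → ring B + dihydrofuran → dihydrofuran opened → cyclopropane → dihydrofuran re-closed.

Assumption: terpenoid carbons are numbered C1–C15 as in aristolane and the acetophenone ring 1'–6' (1' acyl, 5' C-link, 6' O-link); the ligand antipode in step 6 is the one giving the (1R,4R,5S,10S) adduct.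

CIP labels at C1 and C5 change along the route because substituent priorities change; the geometry does not.

**Step 1**
Reactants: 1 2',6'-dihydroxy-4'-methoxyacetophenone
Product: 2 1-[2-(benzyloxy)-6-hydroxy-4-methoxyphenyl]ethan-1-one
Conditions: BnBr (1.05 equiv), K2CO3 (1.1 equiv), acetone, reflux
Reagents that add atoms: benzyl bromide, BrCc1ccccc1
Why: Williamson mono-etherification; after one O-alkylation the remaining phenol is held in the hydrogen bond to the ketone and is not alkylated, which differentiates the two phenols of the symmetric starting material.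

**Step 2**
Reactants: 2 1-[2-(benzyloxy)-6-hydroxy-4-methoxyphenyl]ethan-1-one
Product: 3 1-[6-(benzyloxy)-2-hydroxy-3-iodo-4-methoxyphenyl]ethan-1-one
Conditions: NIS (1.05 equiv), TFA (cat.), MeCN, 0 °C → rt
Reagents that add atoms: N-iodosuccinimide, O=C1CCC(=O)N1I
Why: electrophilic aromatic iodination ortho to the free phenol (the site between OH and OMe is activated and less hindered than the one between OBn and OMe), which puts the diene handle next to the oxygen that will carry ring A.

**Step 3**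
Reactants: 3 1-[6-(benzyloxy)-2-hydroxy-3-iodo-4-methoxyphenyl]ethan-1-one; 4 2-fluoro-3-methylbenzaldehyde
Product: 5 2-[2-acetyl-3-(benzyloxy)-6-iodo-5-methoxyphenoxy]-3-methylbenzaldehyde
Conditions: Cs2CO3 (1.2 equiv), DMF, 100 °C
Reagents that add atoms: none
Why: SNAr (addition–elimination) of the phenoxide on the ortho-formyl-activated aryl fluoride; being metal-free it tolerates the four ortho substituents and leaves the aryl iodide untouched.

**Step 4**
Reactants: 5 2-[2-acetyl-3-(benzyloxy)-6-iodo-5-methoxyphenoxy]-3-methylbenzaldehyde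
Product: 7 1-[6-(benzyloxy)-2-(2-hydroxy-6-methylphenoxy)-3-iodo-4-methoxyphenyl]ethan-1-one, via aryl formate 6 (not isolated)
Conditions: mCPBA (1.3 equiv), CH2Cl2, 0 °C → rt; then K2CO3 (cat.), MeOH, rt
Reagents that add atoms: mCPBA, OOC(=O)c1cccc(Cl)c1
Why: Dakin-type Baeyer–Villiger oxidation (migration of the o-aryloxy-substituted aryl group) followed by methanolysis of the formate; the aldehyde reacts much faster than the hindered aryl methyl ketone.

**Step 5**
Reactants: 7 1-[6-(benzyloxy)-2-(2-hydroxy-6-methylphenoxy)-3-iodo-4-methoxyphenyl]ethan-1-one; 8 (E)-penta-1,3-diene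
Product: 9 1-[6-(benzyloxy)-2-(2-hydroxy-6-methylphenoxy)-4-methoxy-3-[(1E,3E)-penta-1,3-dien-1-yl]phenyl]ethan-1-one
Conditions: Pd(OAc)2 (5 mol %), n-Bu4NCl (1 equiv), NaHCO3 (2.5 equiv), 8 (5 equiv), DMF, 80 °C, sealed tube
Reagents that add atoms: none
Why: Heck reaction under Jeffery conditions; aryl-Pd adds to the unsubstituted diene terminus and β-hydride elimination gives the conjugated (1E,3E)-1-aryl diene, while both ortho positions of the phenoxy ring are blocked so no dibenzofuran can form.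

**Step 6**
Reactants: 9 1-[6-(benzyloxy)-2-(2-hydroxy-6-methylphenoxy)-4-methoxy-3-[(1E,3E)-penta-1,3-dien-1-yl]phenyl]ethan-1-one
Product: 11 (1R,4R,5S,10S)-tetracyclic ene-dione (O6'–C10/C5'–C1 cis-fused dihydrobenzofuran; C2=C3 and C6=C7; C8=O and C9=O; 1'-acetyl 2'-OBn 4'-OMe), via o-quinone 10 (not isolated)
Conditions: IBX (1.2 equiv), DMF, 0 °C → rt; extractive work-up into CH2Cl2; then Cu(OTf)2/t-Bu-box (20 mol %, the ligand enantiomer that delivers 11), 4 Å MS, −40 → 0 °C
Reagents that add atoms: IBX, O=C1OI(=O)(O)c2ccccc12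
Why: Proposed new method: IBX oxidises the electron-rich phenol at its free ortho position to the 3-aryloxy-4-methyl-o-quinone (known phenol → o-quinone oxidation), whose 1,2-dicarbonyl chelates the chiral Cu(II)–bis(oxazoline) so that the tethered electron-rich diene adds to one face of C5=C10 in an intramolecular Diels–Alder reaction (C4→C5 bond leading; closest precedents are Cu–box Diels–Alder reactions of chelating dienophiles and o-quinone-monoketal IMDA/Cope cascades), and the three-atom aryl-ether tether forces the exo mode so that C1–aryl, C4–Me, C5–Me and C10–O end up all syn while ring B and the dihydrofuran form together.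

**Step 7**
Reactants: 11 (1R,4R,5S,10S)-tetracyclic ene-dione; 12 isopropyldiphenylsulfonium tetrafluoroborate
Product: 14 (1S,4R,5R,6S,7R)-1-[3-acetyl-4-(benzyloxy)-2-hydroxy-6-methoxyphenyl]-9-hydroxyaristola-2,9-dien-8-one, via dienone 13 (not isolated)
Conditions: SmI2 (2.1 equiv), THF, −78 °C; then Ph2S=CMe2 (from 12, LDA, DME, −78 °C; 2.2 equiv), −78 → −20 °C; H2O
Reagents that add atoms: none
Why: SmI2 reductive cleavage of the α-aryloxy 1,2-dione (two-electron reduction, then β-elimination of the phenoxide) makes C10 planar as the diosphenolate dienone, and Corey–Chaykovsky cyclopropanation with diphenylsulfonium isopropylide then takes the only free enone (C6=C7) from the face anti to the angular C14 methyl (as in the 2-diazopropane route to aristolone and ylide additions to steroidal 1,4-dien-3-ones), setting C6 and C7, while the dianionic substrate protects C1 from epimerisation.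

**Step 8**
Reactants: 14 (1S,4R,5R,6S,7R)-1-[3-acetyl-4-(benzyloxy)-2-hydroxy-6-methoxyphenyl]-9-hydroxyaristola-2,9-dien-8-one
Product: 15 (1S,4R,5R,6S,7R)-1-(3-acetyl-2,4-dihydroxy-6-methoxyphenyl)-9-hydroxyaristol-9-en-8-one
Conditions: H2 (1 atm), 10 % Pd/C, EtOAc–EtOH, rt
Reagents that add atoms: none
Why: heterogeneous hydrogenation of the only unconjugated C=C (C2=C3) with concurrent hydrogenolysis of the benzyl ether; the tetrasubstituted enol C=C and the cyclopropyl ketone are inert under these mild conditions.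

**Step 9**
Reactants: 15 (1S,4R,5R,6S,7R)-1-(3-acetyl-2,4-dihydroxy-6-methoxyphenyl)-9-hydroxyaristol-9-en-8-one; 16 4-methoxybenzaldehyde
Product: 18 (1S,4R,5R,6S,7R)-1-{2,4-dihydroxy-6-methoxy-3-[(E)-3-(4-methoxyphenyl)prop-2-enoyl]phenyl}-9-hydroxyaristol-9-en-8-one, via aldol adduct 17 (not isolated)
Conditions: 16 (2 equiv), 50 % aq. KOH, EtOH, Ar, 0 °C → rt; then cold 1 M HCl to pH 5
Reagents that add atoms: none
Why: Claisen–Schmidt (crossed aldol) condensation with E1cB dehydration to the (E)-enone, run before the 1,2-dione exists because the diosphenolate is inert to hydroxide whereas the non-enolisable dione could undergo benzilic acid rearrangement.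

**Step 10**
Reactants: 18 (1S,4R,5R,6S,7R)-1-{2,4-dihydroxy-6-methoxy-3-[(E)-3-(4-methoxyphenyl)prop-2-enoyl]phenyl}-9-hydroxyaristol-9-en-8-one
Product: 19 CNP0121765.1 (1R,4R,5R,6S,7R,10S)
Conditions: PhI(OAc)2 (1.05 equiv), MeCN, −20 → 0 °C
Reagents that add atoms: none
Why: iodine(III)-mediated dehydrogenative enol–phenol C–O coupling (umpolung of the diosphenol through its iodine(III) enolate, 5-exo attack by the only phenol that can reach C10); the oxygen is delivered from the face of the C1–aryl bond, so C1 sets the cis-fused dihydrofuran and the 10S centre, and the 8,9-dione is unveiled.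

**Compound list**
1 | 2',6'-dihydroxy-4'-methoxyacetophenone | CC(=O)c1c(O)cc(OC)cc1O | starting material
2 | 1-[2-(benzyloxy)-6-hydroxy-4-methoxyphenyl]ethan-1-one | CC(=O)c1c(OCc2ccccc2)cc(OC)cc1O | intermediate
3 | 1-[6-(benzyloxy)-2-hydroxy-3-iodo-4-methoxyphenyl]ethan-1-one | CC(=O)c1c(OCc2ccccc2)cc(OC)c(I)c1O | intermediate
4 | 2-fluoro-3-methylbenzaldehyde | Cc1cccc(C=O)c1F | starting material
5 | 2-[2-acetyl-3-(benzyloxy)-6-iodo-5-methoxyphenoxy]-3-methylbenzaldehyde | CC(=O)c1c(OCc2ccccc2)cc(OC)c(I)c1Oc1c(C)cccc1C=O | intermediate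
6 | 2-[2-acetyl-3-(benzyloxy)-6-iodo-5-methoxyphenoxy]-3-methylphenyl formate | CC(=O)c1c(OCc2ccccc2)cc(OC)c(I)c1Oc1c(C)cccc1OC=O | intermediate (not isolated)
7 | 1-[6-(benzyloxy)-2-(2-hydroxy-6-methylphenoxy)-3-iodo-4-methoxyphenyl]ethan-1-one | CC(=O)c1c(OCc2ccccc2)cc(OC)c(I)c1Oc1c(C)cccc1O | intermediate
8 | (E)-penta-1,3-diene (trans-piperylene) | C=C/C=C/C | starting material
9 | 1-[6-(benzyloxy)-2-(2-hydroxy-6-methylphenoxy)-4-methoxy-3-[(1E,3E)-penta-1,3-dien-1-yl]phenyl]ethan-1-one | CC(=O)c1c(OCc2ccccc2)cc(OC)c(/C=C/C=C/C)c1Oc1c(C)cccc1O | intermediate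
10 | 3-[2-acetyl-3-(benzyloxy)-5-methoxy-6-[(1E,3E)-penta-1,3-dien-1-yl]phenoxy]-4-methylcyclohexa-3,5-diene-1,2-dione | CC(=O)c1c(OCc2ccccc2)cc(OC)c(/C=C/C=C/C)c1OC1=C(C)C=CC(=O)C1=O | intermediate (not isolated)
11 | (1R,4R,5S,10S)-tetracyclic ene-dione: O6'–C10/C5'–C1 cis-fused dihydrobenzofuran on a 4,5-dimethyl bicyclic 2,6-diene-8,9-dione; C1–aryl, C4–Me, C5–Me, C10–O all syn; 1'-acetyl, 2'-OBn, 4'-OMe | CC(=O)c2c(OCc6ccccc6)cc(OC)c3c2O[C@]24C(=O)C(=O)C=C[C@@]2(C)[C@H](C)C=C[C@H]34 | intermediate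
12 | isopropyldiphenylsulfonium tetrafluoroborate | CC(C)[S+](c1ccccc1)c1ccccc1.F[B-](F)(F)F | starting material
13 | (4aS,5R,8S)-8-[3-acetyl-4-(benzyloxy)-2-hydroxy-6-methoxyphenyl]-1-hydroxy-4a,5-dimethyl-5,8-dihydronaphthalen-2(4aH)-one (formed as its Sm(III) dienolate–phenoxide) | CC(=O)c1c(OCc2ccccc2)cc(OC)c(c1O)[C@H]3C=C[C@@H](C)[C@]4(C)C=CC(=O)C(O)=C34 | intermediate (not isolated)
14 | (1S,4R,5R,6S,7R)-1-[3-acetyl-4-(benzyloxy)-2-hydroxy-6-methoxyphenyl]-9-hydroxyaristola-2,9-dien-8-one (cyclopropane anti to the C14/C15 methyls) | CC(=O)c1c(OCc2ccccc2)cc(OC)c(c1O)[C@H]3C=C[C@@H](C)[C@]4(C)[C@@H]5C(C)(C)[C@@H]5C(=O)C(O)=C34 | intermediate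
15 | (1S,4R,5R,6S,7R)-1-(3-acetyl-2,4-dihydroxy-6-methoxyphenyl)-9-hydroxyaristol-9-en-8-one | CC(=O)c1c(O)cc(OC)c(c1O)[C@H]3CC[C@@H](C)[C@]4(C)[C@@H]5C(C)(C)[C@@H]5C(=O)C(O)=C34 | intermediate
16 | 4-methoxybenzaldehyde | COc1ccc(C=O)cc1 | starting material
17 | (1S,4R,5R,6S,7R)-1-{2,4-dihydroxy-3-[3-hydroxy-3-(4-methoxyphenyl)propanoyl]-6-methoxyphenyl}-9-hydroxyaristol-9-en-8-one (carbinol epimers) | COc1ccc(C(O)CC(=O)c2c(O)cc(OC)c(c2O)[C@H]3CC[C@@H](C)[C@]4(C)[C@@H]5C(C)(C)[C@@H]5C(=O)C(O)=C34)cc1 | intermediate (not isolated)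
18 | (1S,4R,5R,6S,7R)-1-{2,4-dihydroxy-6-methoxy-3-[(E)-3-(4-methoxyphenyl)prop-2-enoyl]phenyl}-9-hydroxyaristol-9-en-8-one | COc1ccc(/C=C/C(=O)c2c(O)cc(OC)c(c2O)[C@H]3CC[C@@H](C)[C@]4(C)[C@@H]5C(C)(C)[C@@H]5C(=O)C(O)=C34)cc1 | intermediate
19 | CNP0121765.1, (1R,4R,5R,6S,7R,10S) | COc1ccc(/C=C/C(=O)c2c(O)cc(OC)c3c2O[C@]24C(=O)C(=O)[C@@H]5[C@@H](C5(C)C)[C@@]2(C)[C@H](C)CC[C@H]34)cc1 | target

**Summary**
Total step count: 10. Longest linear sequence: 10 steps (1 → 19).

Steps most likely to fail:

Step 6 (enantioselective o-quinone IMDA): the uncatalysed cycloaddition may outrun the chiral Lewis acid, or the induction may be low. The fallback sets out from 9 and comes back at 11. Oxidise 9 with IBX as before and let o-quinone 10 cyclise thermally without catalyst (toluene, 40–60 °C); this gives 11 together with its mirror image ent-11 F1 as the racemate. Separate by preparative chiral SFC and carry on only 11.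

Step 7 (one-pot reductive C10–O release and cyclopropanation): the Sm(III) dienolate may not accept the bulky ylide next to the quaternary C5. The fallback sets out from 11 and comes back at 14. Quench the SmI2 cleavage with TBSOTf/2,6-lutidine to isolate the dienone as its bis-TBS ether F2. Add 2-diazopropane (Et2O, −40 °C) across C6=C7, anti to C14 as in the classical aristolone synthesis, to give the Δ1-pyrazoline F3. Photolysis (350 nm, −20 °C) extrudes nitrogen to the bis-TBS cyclopropane F4, and buffered TBAF returns 14.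

Step 10 (oxidative furan closure in the presence of the dihydroxychalcone): iodine(III) may attack the chalcone phenols, or the chalcone may cyclise to a flavanone first. The fallback sets out from 15 and comes back at 19. Close the furan before the enone is present, by one-electron phenol–enol coupling of 15 with Ag2O (benzene, rt), to the acetyl analogue of the target F5. Then build the chalcone without hydroxide: LiHMDS (THF, −78 °C) and 16 give the β-hydroxy ketone F6, and PPTS (cat., CH2Cl2, rt) dehydrates this p-methoxybenzylic carbinol to 19.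

**Further compounds**
F1 | step 6 | ent-11, (1S,4S,5R,10R)-tetracyclic ene-dione | CC(=O)c2c(OCc6ccccc6)cc(OC)c3c2O[C@@]24C(=O)C(=O)C=C[C@]2(C)[C@@H](C)C=C[C@@H]34
F2 | step 7 | bis(tert-butyldimethylsilyl) ether of dienone 13 | CC(=O)c1c(OCc2ccccc2)cc(OC)c(c1O[Si](C)(C)C(C)(C)C)[C@H]3C=C[C@@H](C)[C@]4(C)C=CC(=O)C(O[Si](C)(C)C(C)(C)C)=C34
F3 | step 7 | Δ1-pyrazoline from 2-diazopropane and F2 (C11 on C6, N on C7, anti to C14) | CC(=O)c1c(OCc2ccccc2)cc(OC)c(c1O[Si](C)(C)C(C)(C)C)[C@H]3C=C[C@@H](C)[C@]4(C)[C@@H]5C(C)(C)N=N[C@@H]5C(=O)C(O[Si](C)(C)C(C)(C)C)=C34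
F4 | step 7 | bis(tert-butyldimethylsilyl) ether of 14 | CC(=O)c1c(OCc2ccccc2)cc(OC)c(c1O[Si](C)(C)C(C)(C)C)[C@H]3C=C[C@@H](C)[C@]4(C)[C@@H]5C(C)(C)[C@@H]5C(=O)C(O[Si](C)(C)C(C)(C)C)=C34
F5 | step 10 | acetyl analogue of 19 (methyl ketone in place of the enone), (1R,4R,5R,6S,7R,10S) | CC(=O)c2c(O)cc(OC)c3c2O[C@]24C(=O)C(=O)[C@@H]5[C@@H](C5(C)C)[C@@]2(C)[C@H](C)CC[C@H]34
F6 | step 10 | β-hydroxy ketone from F5 and 16 (carbinol epimers) | COc1ccc(C(O)CC(=O)c2c(O)cc(OC)c3c2O[C@]24C(=O)C(=O)[C@@H]5[C@@H](C5(C)C)[C@@]2(C)[C@H](C)CC[C@H]34)cc1
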